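**Retrosynthetic overview**
1. Target 22 comes from Teuber oxidation of chlororesorcinol 21, which comes from ring chlorination and desilylation of the coupled product 19.
2. Key disconnection: the alkene-carbon/carbinol-carbon bond of 19 is made from aldehyde 11 and aryl butyne 18 by a new enantioselective nickel-catalysed reductive coupling (sets the carbinol centre and the E alkene).
3. Aldehyde 11 comes from allyl ketone 9, made by conjugate methylation of enone 7 (quaternary centre, methyl trans to the C4 methyl) and kinetic protonation at C2.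
4. Enone 7 comes from enone 4, made by an organocatalytic Michael addition and aldol condensation of propanal and ethyl vinyl ketone; alkyne 18 comes from orcinol by ortho-lithiation and propargylation.
5. Ring order: the cyclohexanone ring is closed first (step 2); the benzene ring is bought and is oxidised to the quinone in the last step.

Assumption: the target is taken exactly as drawn (side chain cis to both flanking ring methyls), and the catalyst and ligand antipodes named are those expected to give this sense; the mirror-image catalyst or ligand is used if a sense proves opposite.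

**Route**

Step 1
Reactants: 1 propanal; 2 pent-1-en-3-one
Product: 3 (2S)-2-methyl-5-oxoheptanal
Conditions: (R)-2-[methoxy(diphenyl)methyl]pyrrolidine (5 mol%), ethyl 3,4-dihydroxybenzoate (20 mol%), neat, 4 °C
Reagents that add atoms: none
Why: Enamine-catalysed asymmetric Michael addition in which the diphenyl(methoxy)methyl group shields one face of the E-enamine of propanal, so the vinyl ketone adds to the open face and sets the 2S methyl centre.

Step 2
Reactants: 3
Product: 4 (4S)-2,4-dimethylcyclohex-2-en-1-one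
Conditions: LiOH, i-PrOH, 25 °C
Reagents that add atoms: none
Why: Intramolecular aldol condensation (Robinson-type closure) of the ethyl ketone onto the aldehyde forms the six-membered enone under mild base, and the existing stereocentre is not involved.

Step 3
Reactants: 4; 5 allylmagnesium bromide
Product: 6 trimethyl{[(3R,4S)-2,4-dimethyl-3-(prop-2-en-1-yl)cyclohex-1-en-1-yl]oxy}silane
Conditions: CuBr·SMe2 (1.5 equiv), LiCl, Me3SiCl, THF, −78 °C; Et3N/pentane work-up
Reagents that add atoms: chlorotrimethylsilane, C[Si](C)(C)Cl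
Why: Silyl-chloride-assisted conjugate addition of an allylcopper reagent gives the regiodefined silyl enol ether, allyl entering trans to the C4 methyl at a C3 centre that is erased in step 4.

Step 4
Reactants: 6
Product: 7 (4S)-2,4-dimethyl-3-(prop-2-en-1-yl)cyclohex-2-en-1-one
Conditions: Pd(OAc)2 (1.05 equiv), MeCN, 25 °C
Reagents that add atoms: none
Why: Saegusa–Ito oxidation, in which the palladium enolate at C2 loses the syn C3 hydrogen by β-hydride elimination to give the tetrasubstituted enone regiospecifically, leaving C4 untouched.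

Step 5
Reactants: 7
Product: 9 (2S,3S,4S)-2,3,4-trimethyl-3-(prop-2-en-1-yl)cyclohexan-1-one, via silyl enol ether 8 (not isolated)
Conditions: Me2CuLi (from MeLi, CuI; 3 equiv), Me3SiCl, THF, −78 → −20 °C; then 1 M HCl, THF, 0 °C, 10 min
Reagents that add atoms: lithium dimethylcuprate, [Li+].C[Cu-]C
Why: Cuprate conjugate addition followed by kinetic C-protonation, the methyl attacking C3 axially anti to the pseudoaxial C4 methyl (so allyl ends cis to it) and the proton entering C2 anti to the axial allyl group (so the C2 methyl is equatorial and cis to the side chain).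

Step 6
Reactants: 9
Product: 11 2-[(1S,2S,6S)-1,2,6-trimethyl-3-oxocyclohexyl]acetaldehyde, via ozonide 10 (not isolated)
Conditions: O3, CH2Cl2, −78 °C; then PPh3, −78 → 25 °C
Reagents that add atoms: ozone, [O-][O+]=O
Why: Ozonolysis with reductive work-up cleaves only the terminal alkene to the aldehyde under neutral conditions that leave the three ring stereocentres intact.

Step 7
Reactants: 12 5-methylbenzene-1,3-diol (orcinol)
Product: 13 1,3-bis(methoxymethoxy)-5-methylbenzene
Conditions: MeOCH2Cl, i-Pr2NEt, CH2Cl2, 0 → 25 °C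
Reagents that add atoms: chloromethyl methyl ether, COCCl
Why: Williamson-type O-alkylation installs two methoxymethyl ethers that serve as ortho-directing groups.

Step 8
Reactants: 13; 14 1-bromobut-2-yne
Product: 16 2-(but-2-yn-1-yl)-1,3-bis(methoxymethoxy)-5-methylbenzene, via aryllithium 15 (not isolated)
Conditions: n-BuLi, THF, 0 °C; then 14, −78 → 25 °C
Reagents that add atoms: none
Why: Directed ortho-metalation between the two acetal oxygens followed by SN2 alkylation at the primary propargylic carbon, attack at the methyl-bearing alkyne terminus being disfavoured.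

Step 9
Reactants: 16
Product: 17 2-(but-2-yn-1-yl)-5-methylbenzene-1,3-diol
Conditions: HCl (cat.), MeOH, 40 °C
Reagents that add atoms: none
Why: Acid-catalysed acetal methanolysis removes both methoxymethyl groups at a stage where nothing acid-sensitive is present.

Step 10
Reactants: 17
Product: 18 {[2-(but-2-yn-1-yl)-5-methyl-1,3-phenylene]bis(oxy)}bis[tert-butyl(dimethyl)silane]
Conditions: t-BuMe2SiCl, imidazole, DMF, 25 °C
Reagents that add atoms: tert-butyl(chloro)dimethylsilane, CC(C)(C)[Si](C)(C)Cl
Why: Silylation of both phenols gives ethers that are inert to zerovalent nickel and silane and are later removed by buffered fluoride without acid or strong base.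

Step 11
Reactants: 11; 18
Product: 19 (2S,3S,4S)-3-[(2S,3E)-5-(2,6-bis{[tert-butyl(dimethyl)silyl]oxy}-4-methylphenyl)-3-methyl-2-[(triethylsilyl)oxy]pent-3-en-1-yl]-2,3,4-trimethylcyclohexan-1-one
Conditions: Ni(cod)2 (10 mol%), (4R,5R)-4,5-bis(3,5-di-tert-butylphenyl)-1,3-bis(2-methylnaphthalen-1-yl)-4,5-dihydro-1H-imidazol-3-ium tetrafluoroborate (10 mol%), KOt-Bu (10 mol%), Et3SiH (2 equiv), THF, 25 °C
Reagents that add atoms: triethylsilane, CC[SiH](CC)CC
Why: Proposed new method: a zerovalent nickel complex of a new C2-symmetric chiral N-heterocyclic carbene couples the aldehyde (the hindered ketone is left alone) and the unactivated methyl/benzyl-type alkyne by oxidative cyclization to an oxanickelacyclopentene, the C–C bond forming at the methyl-bearing alkyne carbon because the small methyl sits next to the aldehyde substituent and the bulky 2,6-disiloxybenzyl group next to the metal, the ligand selecting the aldehyde face that gives the 2S carbinol (the minor epimer is a separable diastereomer), and σ-bond metathesis with Et3SiH then C–H reductive elimination deliver H and C syn so that only the E trisubstituted alkene forms; the closest known reaction type is the nickel–carbene-catalysed reductive coupling of aldehydes and alkynes with silanes, which has not been shown to give high regio- and enantiocontrol for methyl-alkyl alkynes with β-quaternary aliphatic keto aldehydes.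

Step 12
Reactants: 19
Product: 20 (2S,3S,4S)-3-[(2S,3E)-5-(2,6-dihydroxy-4-methylphenyl)-2-hydroxy-3-methylpent-3-en-1-yl]-2,3,4-trimethylcyclohexan-1-one
Conditions: Bu4NF, AcOH (1:1, 4 equiv), THF, 0 → 25 °C
Reagents that add atoms: none
Why: Buffered fluoride desilylation cleaves the two aryl silyl ethers and the allylic triethylsilyl ether near neutral pH, so the epimerisable C2 centre and the allylic alcohol are not disturbed.

Step 13
Reactants: 20
Product: 21 (2S,3S,4S)-3-[(2S,3E)-5-(3-chloro-2,6-dihydroxy-4-methylphenyl)-2-hydroxy-3-methylpent-3-en-1-yl]-2,3,4-trimethylcyclohexan-1-one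
Conditions: N-chlorosuccinimide (1.0 equiv), MeCN, −20 → 0 °C, dark
Reagents that add atoms: N-chlorosuccinimide, O=C1CCC(=O)N1Cl
Why: Electrophilic aromatic chlorination, the resorcinol ring (two equivalent positions ortho and para to hydroxyl) being far more nucleophilic than the trisubstituted alkene, so one equivalent gives a single monochloro regioisomer.

Step 14
Reactants: 21
Product: 22 2-chloro-5-hydroxy-3-methyl-6-{(2E,4S)-4-hydroxy-3-methyl-5-[(1S,2S,6S)-1,2,6-trimethyl-3-oxocyclohexyl]pent-2-en-1-yl}cyclohexa-2,5-diene-1,4-dione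
Conditions: (KSO3)2NO (2.5 equiv), KH2PO4 buffer, acetone/H2O, 0 → 25 °C
Reagents that add atoms: potassium nitrosodisulfonate, [K+].[K+].[O]N(S(=O)(=O)[O-])S(=O)(=O)[O-]
Why: Teuber oxidation, in which the phenoxyl radical is trapped by a second nitrosodisulfonate at the only free ring position (para to one hydroxyl) and collapses to the 2-hydroxy-1,4-benzoquinone without touching any stereocentre.

**Compound list**
1 | propanal | CCC=O | starting material
2 | pent-1-en-3-one | C=CC(=O)CC | starting material
3 | (2S)-2-methyl-5-oxoheptanal | CCC(=O)CC[C@H](C)C=O | intermediate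
4 | (4S)-2,4-dimethylcyclohex-2-en-1-one | O=C1CC[C@H](C)C=C1C | intermediate
5 | allylmagnesium bromide | C=CC[Mg]Br | starting material
6 | trimethyl{[(3R,4S)-2,4-dimethyl-3-(prop-2-en-1-yl)cyclohex-1-en-1-yl]oxy}silane | C[Si](C)(C)OC1=C(C)[C@H](CC=C)[C@@H](C)CC1 | intermediate
7 | (4S)-2,4-dimethyl-3-(prop-2-en-1-yl)cyclohex-2-en-1-one | O=C1CC[C@H](C)C(CC=C)=C1C | intermediate
8 | trimethyl{[(3S,4S)-2,3,4-trimethyl-3-(prop-2-en-1-yl)cyclohex-1-en-1-yl]oxy}silane | C[Si](C)(C)OC1=C(C)[C@@](C)(CC=C)[C@@H](C)CC1 | intermediate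
9 | (2S,3S,4S)-2,3,4-trimethyl-3-(prop-2-en-1-yl)cyclohexan-1-one | C=CC[C@]1(C)[C@H](C)C(=O)CC[C@@H]1C | intermediate
10 | (2S,3S,4S)-2,3,4-trimethyl-3-[(1,2,4-trioxolan-3-yl)methyl]cyclohexan-1-one (both epimers at the trioxolane carbon) | C1OOC(O1)C[C@]2(C)[C@H](C)C(=O)CC[C@@H]2C | intermediate
11 | 2-[(1S,2S,6S)-1,2,6-trimethyl-3-oxocyclohexyl]acetaldehyde | O=CC[C@]1(C)[C@H](C)C(=O)CC[C@@H]1C | intermediate
12 | 5-methylbenzene-1,3-diol (orcinol) | Cc1cc(O)cc(O)c1 | starting material
13 | 1,3-bis(methoxymethoxy)-5-methylbenzene | Cc1cc(OCOC)cc(OCOC)c1 | intermediate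
14 | 1-bromobut-2-yne | CC#CCBr | starting material
15 | [2,6-bis(methoxymethoxy)-4-methylphenyl]lithium | [Li]c1c(OCOC)cc(C)cc1OCOC | intermediate
16 | 2-(but-2-yn-1-yl)-1,3-bis(methoxymethoxy)-5-methylbenzene | CC#CCc1c(OCOC)cc(C)cc1OCOC | intermediate
17 | 2-(but-2-yn-1-yl)-5-methylbenzene-1,3-diol | CC#CCc1c(O)cc(C)cc1O | intermediate
18 | {[2-(but-2-yn-1-yl)-5-methyl-1,3-phenylene]bis(oxy)}bis[tert-butyl(dimethyl)silane] | CC#CCc1c(O[Si](C)(C)C(C)(C)C)cc(C)cc1O[Si](C)(C)C(C)(C)C | intermediate
19 | (2S,3S,4S)-3-[(2S,3E)-5-(2,6-bis{[tert-butyl(dimethyl)silyl]oxy}-4-methylphenyl)-3-methyl-2-[(triethylsilyl)oxy]pent-3-en-1-yl]-2,3,4-trimethylcyclohexan-1-one | Cc1cc(O[Si](C)(C)C(C)(C)C)c(C/C=C(\C)[C@@H](O[Si](CC)(CC)CC)C[C@]2(C)[C@H](C)C(=O)CC[C@@H]2C)c(O[Si](C)(C)C(C)(C)C)c1 | intermediate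
20 | (2S,3S,4S)-3-[(2S,3E)-5-(2,6-dihydroxy-4-methylphenyl)-2-hydroxy-3-methylpent-3-en-1-yl]-2,3,4-trimethylcyclohexan-1-one | Cc1cc(O)c(C/C=C(\C)[C@@H](O)C[C@]2(C)[C@H](C)C(=O)CC[C@@H]2C)c(O)c1 | intermediate
21 | (2S,3S,4S)-3-[(2S,3E)-5-(3-chloro-2,6-dihydroxy-4-methylphenyl)-2-hydroxy-3-methylpent-3-en-1-yl]-2,3,4-trimethylcyclohexan-1-one | Cc1cc(O)c(C/C=C(\C)[C@@H](O)C[C@]2(C)[C@H](C)C(=O)CC[C@@H]2C)c(O)c1Cl | intermediate
22 | 2-chloro-5-hydroxy-3-methyl-6-{(2E,4S)-4-hydroxy-3-methyl-5-[(1S,2S,6S)-1,2,6-trimethyl-3-oxocyclohexyl]pent-2-en-1-yl}cyclohexa-2,5-diene-1,4-dione | CC1=C(Cl)C(=O)C(C/C=C(\C)[C@@H](O)C[C@]2(C)[C@H](C)C(=O)CC[C@@H]2C)=C(O)C1=O | target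

**Totals**
Total step count: 14.
Longest linear sequence: 10 steps (steps 1–6, then 11–14); steps 7–10 form the second branch.

**Three steps most likely to fail**

Step 5 (conjugate methylation of the hindered tetrasubstituted enone). If the cuprate does not add, the methyl is brought in as a cyclopropane methylene; the fallback sets out from 7 and comes back at 9. Corey–Chaykovsky cyclopropanation of 7 with dimethylsulfoxonium methylide (Me3S(O)I, NaH, DMSO, 50 °C), the small ylide adding to C3 anti to the C4 methyl, gives (1R,5S,6R)-1,5-dimethyl-6-(prop-2-en-1-yl)bicyclo[4.1.0]heptan-2-one F1. Dissolving-metal reduction (Li, NH3/THF, −78 °C) cleaves the exocyclic cyclopropane bond that overlaps with the carbonyl, turning the methylene into the C3 methyl. Quenching at −78 °C (NH4Cl) protonates C2 anti to the axial allyl group and gives 9.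

Step 11 (the proposed nickel-catalysed coupling; risks are regiocontrol, facial control and slow turnover with the bulky alkyne). The fallback uses known chemistry, sets out from 18 and 11, and comes back at 20. Hydrozirconation of 18 (Cp2Zr(H)Cl, THF, 50 °C, zirconium settling on the methyl-bearing carbon) and iodinolysis (I2, 0 °C) give {[2-[(2E)-3-iodobut-2-en-1-yl]-5-methyl-1,3-phenylene]bis(oxy)}bis[tert-butyl(dimethyl)silane] F2. An asymmetric Nozaki–Hiyama–Kishi reaction of F2 with 11 (CrCl2, NiCl2 cat., chiral oxazoline–sulfonamide ligand, Et3N, THF, 25 °C) adds the alkenyl group to the aldehyde only and gives (2S,3S,4S)-3-[(2S,3E)-5-(2,6-bis{[tert-butyl(dimethyl)silyl]oxy}-4-methylphenyl)-2-hydroxy-3-methylpent-3-en-1-yl]-2,3,4-trimethylcyclohexan-1-one F3, the minor carbinol epimer being a separable diastereomer. Desilylation of F3 with Bu4NF/AcOH as in step 12 gives 20.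

Step 13 (late monochlorination; risks are dichlorination and attack on the alkene). The fallback moves the chlorination to the fragment stage, sets out from 17 and comes back at 21. Chlorination of 17 (N-chlorosuccinimide, MeCN, 0 °C) gives 2-(but-2-yn-1-yl)-4-chloro-5-methylbenzene-1,3-diol F4, which is purified at this simple stage. Silylation (t-BuMe2SiCl, imidazole, DMF) gives {[2-(but-2-yn-1-yl)-4-chloro-5-methyl-1,3-phenylene]bis(oxy)}bis[tert-butyl(dimethyl)silane] F5. Coupling of F5 with 11 under the conditions of step 11 gives (2S,3S,4S)-3-[(2S,3E)-5-(2,6-bis{[tert-butyl(dimethyl)silyl]oxy}-3-chloro-4-methylphenyl)-3-methyl-2-[(triethylsilyl)oxy]pent-3-en-1-yl]-2,3,4-trimethylcyclohexan-1-one F6; the aryl chloride is flanked on both sides and should be slow to react with the nickel catalyst at 25 °C. Desilylation of F6 with Bu4NF/AcOH gives 21.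

**Further compounds**
F1 | step 5 | (1R,5S,6R)-1,5-dimethyl-6-(prop-2-en-1-yl)bicyclo[4.1.0]heptan-2-one | O=C1CC[C@H](C)[C@@]2(CC=C)C[C@@]12C
F2 | step 11 | {[2-[(2E)-3-iodobut-2-en-1-yl]-5-methyl-1,3-phenylene]bis(oxy)}bis[tert-butyl(dimethyl)silane] | C/C(I)=C\Cc1c(O[Si](C)(C)C(C)(C)C)cc(C)cc1O[Si](C)(C)C(C)(C)C
F3 | step 11 | (2S,3S,4S)-3-[(2S,3E)-5-(2,6-bis{[tert-butyl(dimethyl)silyl]oxy}-4-methylphenyl)-2-hydroxy-3-methylpent-3-en-1-yl]-2,3,4-trimethylcyclohexan-1-one | Cc1cc(O[Si](C)(C)C(C)(C)C)c(C/C=C(\C)[C@@H](O)C[C@]2(C)[C@H](C)C(=O)CC[C@@H]2C)c(O[Si](C)(C)C(C)(C)C)c1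
F4 | step 13 | 2-(but-2-yn-1-yl)-4-chloro-5-methylbenzene-1,3-diol | CC#CCc1c(O)cc(C)c(Cl)c1O
F5 | step 13 | {[2-(but-2-yn-1-yl)-4-chloro-5-methyl-1,3-phenylene]bis(oxy)}bis[tert-butyl(dimethyl)silane] | CC#CCc1c(O[Si](C)(C)C(C)(C)C)cc(C)c(Cl)c1O[Si](C)(C)C(C)(C)C
F6 | step 13 | (2S,3S,4S)-3-[(2S,3E)-5-(2,6-bis{[tert-butyl(dimethyl)silyl]oxy}-3-chloro-4-methylphenyl)-3-methyl-2-[(triethylsilyl)oxy]pent-3-en-1-yl]-2,3,4-trimethylcyclohexan-1-one | Cc1cc(O[Si](C)(C)C(C)(C)C)c(C/C=C(\C)[C@@H](O[Si](CC)(CC)CC)C[C@]2(C)[C@H](C)C(=O)CC[C@@H]2C)c(O[Si](C)(C)C(C)(C)C)c1Cl
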